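The whole plan rests on cutting the C2–C3 bond of ring C. C2 is an isolated CH2 group held between O1 and the stereogenic carbon C3, so it can come from a methyl ether on ring A that sits ortho to the C4 carbonyl. Loss of dinitrogen from an α-diazo ketone on a chiral dirhodium catalyst places a carbene on C3, and this carbene takes a C–H bond of that methyl group: a single operation makes the C2–C3 bond, closes ring C and fixes C3. The precursor is a 2-diazo-1,2-diarylethanone with a 2,6-dimethoxy-4-silyloxyphenyl ketone (ring A) and, on the diazo carbon, the fully silylated ring B carrying the TES-protected hydrated geranyl chain.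

Key step: step 14

The facial preference of Rh2(PTAD)4 for this substrate class is not secured by a close analogue; the catalyst enantiomer that leads to the 3S isomer is assigned by a test reaction.

Design of the precursor 23:
- Both oxygens ortho to the aroyl carbon stay methyl ethers, so either tilt of the twisted aroyl group offers an O–CH3 bond and both insertions give one product.
- All ring B oxygens are TBS ethers. An acetal or alkyl ether on O2′ would place an oxygen-activated C–H bond five atoms from the carbene and lead to a dihydrobenzofuran. The MOM groups needed to build ring B are therefore exchanged before the fragments are joined.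
- O7 carries the bulkier TIPS group, because this ether must survive n-BuLi and lies para to the carbonyl, where an aryl silyl ether is most easily lost.
- The tertiary alcohol is a TES ether, which removes the O–H bond that a carbene would take.

Step 1
Reactants: 1 geranyl acetate
Product: 3 (2E)-7-hydroxy-3,7-dimethyloct-2-en-1-yl acetate, via organomercury acetate 2 (not isolated)
Conditions: Hg(OAc)2, THF–H2O, rt; then NaBH4, aq. NaOH, 0 °C
Reagents that add atoms: water, O
Why: Markovnikov oxymercuration–demercuration should hydrate only the electron-rich 6,7-alkene, because the 2,3-alkene is deactivated by the allylic acetate, so the tertiary alcohol forms at C7 and the E-configured C2=C3 bond is left alone.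

Step 2
Reactants: 3 (2E)-7-hydroxy-3,7-dimethyloct-2-en-1-yl acetate
Product: 4 (2E)-3,7-dimethyl-7-(triethylsilyloxy)oct-2-en-1-yl acetate
Conditions: TESOTf, 2,6-lutidine, CH2Cl2, −78 → 0 °C
Reagents that add atoms: triethylsilyl trifluoromethanesulfonate, CC[Si](CC)(CC)OS(=O)(=O)C(F)(F)F
Why: Silyl triflate silylation with 2,6-lutidine is the standard way to cap a hindered tertiary alcohol, and the TES ether withstands base and organolithium reagents yet falls to fluoride at the end.

Step 3
Reactants: 4 (2E)-3,7-dimethyl-7-(triethylsilyloxy)oct-2-en-1-yl acetate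
Product: 5 (2E)-3,7-dimethyl-7-(triethylsilyloxy)oct-2-en-1-ol
Conditions: K2CO3 (cat.), MeOH, rt
Reagents that add atoms: none
Why: Base-catalysed transesterification (methanolysis) removes the acetate while the tertiary TES ether is inert to K2CO3 in methanol.

Step 4
Reactants: 5 (2E)-3,7-dimethyl-7-(triethylsilyloxy)oct-2-en-1-ol
Product: 6 {[(6E)-8-bromo-2,6-dimethyloct-6-en-2-yl]oxy}triethylsilane
Conditions: CBr4, PPh3, CH2Cl2, 0 °C
Reagents that add atoms: carbon tetrabromide, BrC(Br)(Br)Br
Why: The Appel reaction converts the primary allylic alcohol into the bromide under neutral conditions by SN2 displacement of the oxyphosphonium group, without allylic transposition or loss of the E-geometry.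

Step 5
Reactants: 7 resorcinol
Product: 8 1,3-bis(methoxymethoxy)benzene
Conditions: MOMCl, i-Pr2NEt, CH2Cl2, 0 °C → rt
Reagents that add atoms: chloromethyl methyl ether, COCCl
Why: Williamson-type O-alkylation of both phenols installs the MOM ethers that serve as directing groups for the two ortho-lithiations.

Step 6
Reactants: 8 1,3-bis(methoxymethoxy)benzene; 6 {[(6E)-8-bromo-2,6-dimethyloct-6-en-2-yl]oxy}triethylsilane
Product: 10 2-[(2E)-3,7-dimethyl-7-(triethylsilyloxy)oct-2-en-1-yl]-1,3-bis(methoxymethoxy)benzene, via aryllithium 9 (not isolated)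
Conditions: n-BuLi, THF, 0 °C → rt; CuBr·SMe2 (10 mol %), then 6, −78 → 0 °C
Reagents that add atoms: none
Why: Directed ortho-metalation takes place at C2 between the two MOM ethers, and copper-catalysed SN2 allylation of the aryllithium with the primary allylic bromide joins the chain at its terminal carbon with retention of the E-alkene.

Step 7
Reactants: 10 2-[(2E)-3,7-dimethyl-7-(triethylsilyloxy)oct-2-en-1-yl]-1,3-bis(methoxymethoxy)benzene
Product: 12 1-bromo-3-[(2E)-3,7-dimethyl-7-(triethylsilyloxy)oct-2-en-1-yl]-2,4-bis(methoxymethoxy)benzene, via aryllithium 11 (not isolated)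
Conditions: n-BuLi, THF, 0 °C; then BrCl2C–CCl2Br, −78 °C → rt
Reagents that add atoms: 1,2-dibromo-1,1,2,2-tetrachloroethane, ClC(Cl)(Br)C(Cl)(Cl)Br
Why: A second directed ortho-metalation is steered by a MOM oxygen to C4 (equivalent to C6), the only ring C–H bonds ortho to a directing group, and the aryllithium is quenched by electrophilic bromine transfer.

Step 8
Reactants: 12 1-bromo-3-[(2E)-3,7-dimethyl-7-(triethylsilyloxy)oct-2-en-1-yl]-2,4-bis(methoxymethoxy)benzene
Product: 14 4-bromo-2-[(2E)-3,7-dimethyl-7-(triethylsilyloxy)oct-2-en-1-yl]benzene-1,3-diol, via bis(trimethylsilyl) ether 13 (not isolated)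
Conditions: TMSOTf, 2,2′-bipyridyl, MeCN, 0 °C → rt; then H2O
Reagents that add atoms: none
Why: Silyl triflate with 2,2′-bipyridyl cleaves aromatic MOM ethers without protic acid through the aryl trimethylsilyl ethers, which hydrolyse on work-up, so the TES ether survives and the freed phenols cannot cyclise onto the neighbouring alkene.

Step 9
Reactants: 14 4-bromo-2-[(2E)-3,7-dimethyl-7-(triethylsilyloxy)oct-2-en-1-yl]benzene-1,3-diol
Product: 15 1-bromo-2,4-bis(tert-butyldimethylsilyloxy)-3-[(2E)-3,7-dimethyl-7-(triethylsilyloxy)oct-2-en-1-yl]benzene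
Conditions: TBSOTf, 2,6-lutidine, CH2Cl2, 0 °C
Reagents that add atoms: tert-butyldimethylsilyl trifluoromethanesulfonate, CC(C)(C)[Si](C)(C)OS(=O)(=O)C(F)(F)F
Why: Silylation of both phenols with the silyl triflate replaces the acetal groups, whose O–CH2 bonds a carbene would attack, by TBS ethers that offer no activated C–H bond.

Step 10
Reactants: 16 3,5-dimethoxyphenol
Product: 17 (3,5-dimethoxyphenoxy)triisopropylsilane
Conditions: TIPSCl, imidazole, DMF, rt
Reagents that add atoms: chlorotriisopropylsilane, CC(C)[Si](Cl)(C(C)C)C(C)C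
Why: Silylation of the phenol with TIPSCl and imidazole gives an ether bulky enough to withstand n-BuLi and to block lithiation next to it.

Step 11
Reactants: 17 (3,5-dimethoxyphenoxy)triisopropylsilane; 18 N-methoxy-N-methylacetamide
Product: 21 1-[2,6-dimethoxy-4-(triisopropylsilyloxy)phenyl]ethan-1-one, via aryllithium 19 (not isolated), via lithium hemiaminal alkoxide 20 (not isolated)
Conditions: n-BuLi, THF, 0 °C → rt; then 18, −78 → 0 °C; aq. work-up
Reagents that add atoms: none
Why: Directed ortho-metalation occurs at the position flanked by both methoxy groups, and acylation of the aryllithium by the Weinreb amide stops at the ketone because the chelated tetrahedral adduct persists until work-up (Weinreb ketone synthesis).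

Step 12
Reactants: 21 1-[2,6-dimethoxy-4-(triisopropylsilyloxy)phenyl]ethan-1-one; 15 1-bromo-2,4-bis(tert-butyldimethylsilyloxy)-3-[(2E)-3,7-dimethyl-7-(triethylsilyloxy)oct-2-en-1-yl]benzene
Product: 22 2-{2,4-bis(tert-butyldimethylsilyloxy)-3-[(2E)-3,7-dimethyl-7-(triethylsilyloxy)oct-2-en-1-yl]phenyl}-1-[2,6-dimethoxy-4-(triisopropylsilyloxy)phenyl]ethan-1-one
Conditions: Pd2(dba)3 (cat.), Xantphos, K3PO4, toluene, 80 °C
Reagents that add atoms: none
Why: Palladium-catalysed α-arylation of the methyl ketone enolate (Buchwald–Hartwig ketone arylation) forms the C3–C1′ bond; the weak base K3PO4 spares the aryl silyl ethers and the hindered product enolate resists a second arylation.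

Step 13
Reactants: 22 the deoxybenzoin of step 12
Product: 23 2-{2,4-bis(tert-butyldimethylsilyloxy)-3-[(2E)-3,7-dimethyl-7-(triethylsilyloxy)oct-2-en-1-yl]phenyl}-2-diazo-1-[2,6-dimethoxy-4-(triisopropylsilyloxy)phenyl]ethan-1-one
Conditions: p-ABSA, DBU, MeCN, 0 °C → rt
Reagents that add atoms: 4-acetamidobenzenesulfonyl azide, CC(=O)Nc1ccc(cc1)S(=O)(=O)N=[N+]=[N-]
Why: Regitz diazo transfer to the doubly activated benzylic methylene of the deoxybenzoin, deprotonated by DBU, gives the α-aryl-α-diazo ketone.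

Step 14
Reactants: 23 the α-aryl-α-diazo ketone of step 13
Product: 24 (3S)-3-{2,4-bis(tert-butyldimethylsilyloxy)-3-[(2E)-3,7-dimethyl-7-(triethylsilyloxy)oct-2-en-1-yl]phenyl}-5-methoxy-7-(triisopropylsilyloxy)-2,3-dihydro-4H-chromen-4-one
Conditions: Rh2(PTAD)4 (1 mol %; divalent rhodium), 2,2-dimethylbutane, reflux, slow addition of 23
Reagents that add atoms: none
Why: Proposed new method: Rh2(PTAD)4 should expel dinitrogen from 23 to give an aryl/acyl (donor–acceptor) rhodium carbene at the future C3, which takes a hydride-like C–H bond of a flanking O-methyl group through a three-centre transition state and forms the C2–C3 bond in the same event. The closest known reaction types are the dirhodium-catalysed intramolecular insertions of ortho-alkoxyaryl diazo ketones into O–CH2R bonds that give chroman-4-ones and of aryldiazoacetates into ortho-alkoxy C–H bonds that give dihydrobenzofurans, together with enantioselective reactions of α-aryl-α-diazo ketones under Rh2(PTAD)4; insertion into a primary O–CH3 bond by a diaryl diazo ketone has not been shown. Ring C closes as a six-membered ring by 1,6-insertion through C3, C4, C4a, C8a, O1 and C2, the methyl C–H bonds being the only ones on ring A within reach, since no 1,5-C–H bond exists. The new stereocentre C3 is set by the chiral carboxylate ligands on rhodium (catalyst control, no substrate stereocentre), and the catalyst enantiomer is chosen to give 3S. The step needs site selectivity over oxonium-ylide chemistry, insertion into ring B substituents and reaction at the alkene: two equivalent methoxy groups straddle the carbene of the twisted 2,6-disubstituted aroyl group and a methyl oxonium ylide has no easy onward shift, the silyl ethers on ring B present no oxygen-activated C–H bond, and the trisubstituted alkene sits meta to the carbene-bearing carbon and cannot reach it.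

Step 15
Reactants: 24 the (3S)-5-methoxy isoflavanone of step 14
Product: 26 (3S)-3-{2,4-bis(tert-butyldimethylsilyloxy)-3-[(2E)-3,7-dimethyl-7-(triethylsilyloxy)oct-2-en-1-yl]phenyl}-5-hydroxy-7-(triisopropylsilyloxy)-2,3-dihydro-4H-chromen-4-one, via iodomagnesium phenoxide 25 (not isolated)
Conditions: MgI2·OEt2, toluene–Et2O, 50 °C; then aq. work-up
Reagents that add atoms: none
Why: Chelation-controlled demethylation: MgI2 binds the C4 carbonyl and the peri methoxy oxygen so that iodide cleaves only that O–CH3 bond by SN2 attack, under non-basic conditions that should leave C3, the silyl ethers and the alkene untouched.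

Step 16
Reactants: 26 the (3S)-5-hydroxy isoflavanone of step 15
Product: 27 (3S)-3-{2,4-dihydroxy-3-[(2E)-7-hydroxy-3,7-dimethyloct-2-en-1-yl]phenyl}-5,7-dihydroxy-2,3-dihydro-4H-chromen-4-one (CNP0420575.1)
Conditions: HF·pyridine, pyridine, THF, 0 °C → rt
Reagents that add atoms: none
Why: Fluoride-driven cleavage of all four silyl ethers under buffered, weakly acidic conditions frees the phenols and the tertiary alcohol without the base that would enolise C3 or the strong acid that would cyclise a phenol onto the alkene.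

Compound list

1 | geranyl acetate, (2E)-3,7-dimethylocta-2,6-dien-1-yl acetate | CC(C)=CCC/C(C)=C/COC(C)=O | starting material
2 | organomercury acetate, (2E)-6-(acetoxymercurio)-7-hydroxy-3,7-dimethyloct-2-en-1-yl acetate (racemic at C6, not isolated) | CC(C)(O)C([Hg]OC(C)=O)CC/C(C)=C/COC(C)=O | intermediate
3 | (2E)-7-hydroxy-3,7-dimethyloct-2-en-1-yl acetate | CC(C)(O)CCC/C(C)=C/COC(C)=O | intermediate
4 | (2E)-3,7-dimethyl-7-(triethylsilyloxy)oct-2-en-1-yl acetate | CC[Si](CC)(CC)OC(C)(C)CCC/C(C)=C/COC(C)=O | intermediate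
5 | (2E)-3,7-dimethyl-7-(triethylsilyloxy)oct-2-en-1-ol | CC[Si](CC)(CC)OC(C)(C)CCC/C(C)=C/CO | intermediate
6 | {[(6E)-8-bromo-2,6-dimethyloct-6-en-2-yl]oxy}triethylsilane | CC[Si](CC)(CC)OC(C)(C)CCC/C(C)=C/CBr | intermediate
7 | resorcinol, benzene-1,3-diol | Oc1cccc(O)c1 | starting material
8 | 1,3-bis(methoxymethoxy)benzene | COCOc1cccc(OCOC)c1 | intermediate
9 | [2,6-bis(methoxymethoxy)phenyl]lithium (not isolated) | [Li]c1c(OCOC)cccc1OCOC | intermediate
10 | 2-[(2E)-3,7-dimethyl-7-(triethylsilyloxy)oct-2-en-1-yl]-1,3-bis(methoxymethoxy)benzene | COCOc1cccc(OCOC)c1C/C=C(\C)CCCC(C)(C)O[Si](CC)(CC)CC | intermediate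
11 | {3-[(2E)-3,7-dimethyl-7-(triethylsilyloxy)oct-2-en-1-yl]-2,4-bis(methoxymethoxy)phenyl}lithium (not isolated) | [Li]c1ccc(OCOC)c(C/C=C(\C)CCCC(C)(C)O[Si](CC)(CC)CC)c1OCOC | intermediate
12 | 1-bromo-3-[(2E)-3,7-dimethyl-7-(triethylsilyloxy)oct-2-en-1-yl]-2,4-bis(methoxymethoxy)benzene | Brc1ccc(OCOC)c(C/C=C(\C)CCCC(C)(C)O[Si](CC)(CC)CC)c1OCOC | intermediate
13 | 1-bromo-3-[(2E)-3,7-dimethyl-7-(triethylsilyloxy)oct-2-en-1-yl]-2,4-bis(trimethylsilyloxy)benzene (not isolated) | C[Si](C)(C)Oc1ccc(Br)c(O[Si](C)(C)C)c1C/C=C(\C)CCCC(C)(C)O[Si](CC)(CC)CC | intermediate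
14 | 4-bromo-2-[(2E)-3,7-dimethyl-7-(triethylsilyloxy)oct-2-en-1-yl]benzene-1,3-diol | Oc1ccc(Br)c(O)c1C/C=C(\C)CCCC(C)(C)O[Si](CC)(CC)CC | intermediate
15 | 1-bromo-2,4-bis(tert-butyldimethylsilyloxy)-3-[(2E)-3,7-dimethyl-7-(triethylsilyloxy)oct-2-en-1-yl]benzene | CC(C)(C)[Si](C)(C)Oc1ccc(Br)c(O[Si](C)(C)C(C)(C)C)c1C/C=C(\C)CCCC(C)(C)O[Si](CC)(CC)CC | intermediate
16 | 3,5-dimethoxyphenol | COc1cc(O)cc(OC)c1 | starting material
17 | (3,5-dimethoxyphenoxy)triisopropylsilane | COc1cc(OC)cc(O[Si](C(C)C)(C(C)C)C(C)C)c1 | intermediate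
18 | N-methoxy-N-methylacetamide | CC(=O)N(C)OC | starting material
19 | [2,6-dimethoxy-4-(triisopropylsilyloxy)phenyl]lithium (not isolated) | [Li]c1c(OC)cc(O[Si](C(C)C)(C(C)C)C(C)C)cc1OC | intermediate
20 | lithium 1-[2,6-dimethoxy-4-(triisopropylsilyloxy)phenyl]-1-[methoxy(methyl)amino]ethan-1-olate (not isolated) | [Li]OC(C)(N(C)OC)c1c(OC)cc(O[Si](C(C)C)(C(C)C)C(C)C)cc1OC | intermediate
21 | 1-[2,6-dimethoxy-4-(triisopropylsilyloxy)phenyl]ethan-1-one | CC(=O)c1c(OC)cc(O[Si](C(C)C)(C(C)C)C(C)C)cc1OC | intermediate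
22 | 2-{2,4-bis(tert-butyldimethylsilyloxy)-3-[(2E)-3,7-dimethyl-7-(triethylsilyloxy)oct-2-en-1-yl]phenyl}-1-[2,6-dimethoxy-4-(triisopropylsilyloxy)phenyl]ethan-1-one | COc1cc(O[Si](C(C)C)(C(C)C)C(C)C)cc(OC)c1C(=O)Cc1ccc(O[Si](C)(C)C(C)(C)C)c(C/C=C(\C)CCCC(C)(C)O[Si](CC)(CC)CC)c1O[Si](C)(C)C(C)(C)C | intermediate
23 | 2-{2,4-bis(tert-butyldimethylsilyloxy)-3-[(2E)-3,7-dimethyl-7-(triethylsilyloxy)oct-2-en-1-yl]phenyl}-2-diazo-1-[2,6-dimethoxy-4-(triisopropylsilyloxy)phenyl]ethan-1-one | COc1cc(O[Si](C(C)C)(C(C)C)C(C)C)cc(OC)c1C(=O)C(=[N+]=[N-])c1ccc(O[Si](C)(C)C(C)(C)C)c(C/C=C(\C)CCCC(C)(C)O[Si](CC)(CC)CC)c1O[Si](C)(C)C(C)(C)C | intermediate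
24 | (3S)-3-{2,4-bis(tert-butyldimethylsilyloxy)-3-[(2E)-3,7-dimethyl-7-(triethylsilyloxy)oct-2-en-1-yl]phenyl}-5-methoxy-7-(triisopropylsilyloxy)-2,3-dihydro-4H-chromen-4-one | C/C(=C\Cc1c(O[Si](C)(C)C(C)(C)C)ccc([C@H]2COc3cc(O[Si](C(C)C)(C(C)C)C(C)C)cc(OC)c3C2=O)c1O[Si](C)(C)C(C)(C)C)CCCC(C)(C)O[Si](CC)(CC)CC | intermediate
25 | iodomagnesium 5-phenoxide of 26 (not isolated) | C/C(=C\Cc1c(O[Si](C)(C)C(C)(C)C)ccc([C@H]2COc3cc(O[Si](C(C)C)(C(C)C)C(C)C)cc(O[Mg]I)c3C2=O)c1O[Si](C)(C)C(C)(C)C)CCCC(C)(C)O[Si](CC)(CC)CC | intermediate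
26 | (3S)-3-{2,4-bis(tert-butyldimethylsilyloxy)-3-[(2E)-3,7-dimethyl-7-(triethylsilyloxy)oct-2-en-1-yl]phenyl}-5-hydroxy-7-(triisopropylsilyloxy)-2,3-dihydro-4H-chromen-4-one | C/C(=C\Cc1c(O[Si](C)(C)C(C)(C)C)ccc([C@H]2COc3cc(O[Si](C(C)C)(C(C)C)C(C)C)cc(O)c3C2=O)c1O[Si](C)(C)C(C)(C)C)CCCC(C)(C)O[Si](CC)(CC)CC | intermediate
27 | (3S)-3-{2,4-dihydroxy-3-[(2E)-7-hydroxy-3,7-dimethyloct-2-en-1-yl]phenyl}-5,7-dihydroxy-2,3-dihydro-4H-chromen-4-one | C/C(=C\Cc1c(O)ccc([C@H]2COc3cc(O)cc(O)c3C2=O)c1O)CCCC(C)(C)O | target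

Total step count: 16. Longest linear sequence: 13 steps (steps 1–4, 6–9 and 12–16, from geranyl acetate).

Steps most likely to fail

Step 14. The methoxy oxygen may add to the carbene first and divert material through an oxonium ylide to rearranged benzofuranone-type products. The hindered carbene may also dimerise, or the catalyst may discriminate poorly between the faces of a carbene that bears an ortho-substituted aryl group. The fallback uses known reactions only; it sets out from 22 and comes back to the route at 24. One equivalent of MgI2·OEt2 in toluene–Et2O should remove one of the two equivalent ortho methyl ethers by chelation and give the mono-phenol 2-{2,4-bis(tert-butyldimethylsilyloxy)-3-[(2E)-3,7-dimethyl-7-(triethylsilyloxy)oct-2-en-1-yl]phenyl}-1-[2-hydroxy-6-methoxy-4-(triisopropylsilyloxy)phenyl]ethan-1-one F1. Heating with N,N-dimethylformamide dimethyl acetal in toluene should then close the pyranone to the 5-methoxyisoflavone 3-{2,4-bis(tert-butyldimethylsilyloxy)-3-[(2E)-3,7-dimethyl-7-(triethylsilyloxy)oct-2-en-1-yl]phenyl}-5-methoxy-7-(triisopropylsilyloxy)-4H-chromen-4-one F2. Noyori-type asymmetric transfer hydrogenation with RuCl(p-cymene)[(S,S)-TsDPEN] or its mirror image in HCO2H–Et3N reduces the C2=C3 bond and then the ketone under dynamic kinetic resolution. The catalyst enantiomer is chosen to give the cis alcohol (3S,4S)-3-{2,4-bis(tert-butyldimethylsilyloxy)-3-[(2E)-3,7-dimethyl-7-(triethylsilyloxy)oct-2-en-1-yl]phenyl}-5-methoxy-7-(triisopropylsilyloxy)chroman-4-ol F3. Oxidation with Dess–Martin periodinane buffered with NaHCO3 should return the ketone without touching C3 and give 24.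

Step 12. The hot, basic coupling may strip or shift the aryl silyl groups, since the product enolate lies next to the silyl ether on O2′. Oxidative addition into the hindered, electron-rich bromide may also stall. The fallback joins the fragments in a different bond order; it sets out from 15 and 17 and comes back at 22. Bromide 15 is coupled under neutral conditions at room temperature with the Reformatsky reagent made from 2-bromo-1-(morpholin-4-yl)ethan-1-one and zinc dust, using Pd(dba)2 and Q-phos [1,2,3,4,5-pentaphenyl-1′-(di-tert-butylphosphino)ferrocene] in THF. This should give the arylacetic amide 2-{2,4-bis(tert-butyldimethylsilyloxy)-3-[(2E)-3,7-dimethyl-7-(triethylsilyloxy)oct-2-en-1-yl]phenyl}-1-(morpholin-4-yl)ethan-1-one F4. Silyl ether 17 is lithiated as in step 11 to aryllithium 19, which is added to F4 at −78 °C; aqueous work-up should release 22. The C4–C4a bond is then made last, in place of C3–C1′.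

Step 15. The Lewis acid may enolise the chelated ketone, or open ring C reversibly by β-elimination of the O1 phenoxide, and so erode the configuration at C3. The fallback restores the stereocentre after the methyl ether is gone; it sets out from 26 of eroded enantiomeric purity and comes back at 26. Noyori-type asymmetric transfer hydrogenation with RuCl(p-cymene)[(S,S)-TsDPEN] or its mirror image in HCO2H–Et3N keeps C3 epimerising through the amine. By dynamic kinetic resolution it should funnel both enantiomers into the cis alcohol (3S,4S)-3-{2,4-bis(tert-butyldimethylsilyloxy)-3-[(2E)-3,7-dimethyl-7-(triethylsilyloxy)oct-2-en-1-yl]phenyl}-7-(triisopropylsilyloxy)chroman-4,5-diol F5. This acid-sensitive benzylic alcohol is oxidised at once with MnO2 in CH2Cl2, which should give back 26 with C3 fixed.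

Further compounds

F1 | step 14 | 2-{2,4-bis(tert-butyldimethylsilyloxy)-3-[(2E)-3,7-dimethyl-7-(triethylsilyloxy)oct-2-en-1-yl]phenyl}-1-[2-hydroxy-6-methoxy-4-(triisopropylsilyloxy)phenyl]ethan-1-one | COc1cc(O[Si](C(C)C)(C(C)C)C(C)C)cc(O)c1C(=O)Cc1ccc(O[Si](C)(C)C(C)(C)C)c(C/C=C(\C)CCCC(C)(C)O[Si](CC)(CC)CC)c1O[Si](C)(C)C(C)(C)C
F2 | step 14 | 3-{2,4-bis(tert-butyldimethylsilyloxy)-3-[(2E)-3,7-dimethyl-7-(triethylsilyloxy)oct-2-en-1-yl]phenyl}-5-methoxy-7-(triisopropylsilyloxy)-4H-chromen-4-one | COc1cc(O[Si](C(C)C)(C(C)C)C(C)C)cc2occ(-c3ccc(O[Si](C)(C)C(C)(C)C)c(C/C=C(\C)CCCC(C)(C)O[Si](CC)(CC)CC)c3O[Si](C)(C)C(C)(C)C)c(=O)c12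
F3 | step 14 | (3S,4S)-3-{2,4-bis(tert-butyldimethylsilyloxy)-3-[(2E)-3,7-dimethyl-7-(triethylsilyloxy)oct-2-en-1-yl]phenyl}-5-methoxy-7-(triisopropylsilyloxy)chroman-4-ol | C/C(=C\Cc1c(O[Si](C)(C)C(C)(C)C)ccc([C@H]2COc3cc(O[Si](C(C)C)(C(C)C)C(C)C)cc(OC)c3[C@H]2O)c1O[Si](C)(C)C(C)(C)C)CCCC(C)(C)O[Si](CC)(CC)CC
F4 | step 12 | 2-{2,4-bis(tert-butyldimethylsilyloxy)-3-[(2E)-3,7-dimethyl-7-(triethylsilyloxy)oct-2-en-1-yl]phenyl}-1-(morpholin-4-yl)ethan-1-one | O=C(Cc1ccc(O[Si](C)(C)C(C)(C)C)c(C/C=C(\C)CCCC(C)(C)O[Si](CC)(CC)CC)c1O[Si](C)(C)C(C)(C)C)N1CCOCC1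
F5 | step 15 | (3S,4S)-3-{2,4-bis(tert-butyldimethylsilyloxy)-3-[(2E)-3,7-dimethyl-7-(triethylsilyloxy)oct-2-en-1-yl]phenyl}-7-(triisopropylsilyloxy)chroman-4,5-diol | C/C(=C\Cc1c(O[Si](C)(C)C(C)(C)C)ccc([C@H]2COc3cc(O[Si](C(C)C)(C(C)C)C(C)C)cc(O)c3[C@H]2O)c1O[Si](C)(C)C(C)(C)C)CCCC(C)(C)O[Si](CC)(CC)CC
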